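The pyran ring (ring C) of the middle flavan unit is built from two acyclic pieces. In one flask, the sulfur-stabilised benzylic carbanion of a 2-fluoro-4,6-bis(benzyloxy)benzyl phenyl sulfide adds to a chelated (R)-α-oxido aldehyde (C3–C4 bond) and the benzylic alkoxide then displaces the ring A fluoride (O1–C8a bond). The step exploits three features: C8a of ring A, meta to both the C5 and C7 oxygens, as an SNAr site; the cis C2-aryl/C3-oxygen relationship, set by chelate-controlled syn addition; and C4, whose phenylthio group first stabilises the anion and later leaves, so that the resulting gallate serves twice as the C4 electrophile for the 4β→8 bonds.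

Key step: step 7

Remark on the chemistry: C4 of 16 and 18 forms without control and is destroyed again on ionisation, so both are carried as C4 epimer mixtures and their SMILES leave that centre undefined; 11 is stored as its hemiacetal dimer and drawn as the monomer.

Step 1
Reactants: 1 1,3,5-trifluorobenzene
Product: 2 1,3-bis(benzyloxy)-5-fluorobenzene
Conditions: BnOH (2.05 equiv), NaH, NMP, 0 → 100 °C
Reagents that add atoms: benzyl alcohol OCc1ccccc1
Why: Double nucleophilic aromatic substitution of fluoride by sodium benzyloxide, in which each alkoxy group introduced deactivates the ring toward the next attack, so the reaction should stop at the bis-ether.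

Step 2
Reactants: 2 1,3-bis(benzyloxy)-5-fluorobenzene
Product: 4 [2,4-bis(benzyloxy)-6-fluorophenyl]methanol, via aryllithium 3 (not isolated)
Conditions: n-BuLi, THF, −78 °C; then (CH2O)n (cracked), −78 °C → rt
Reagents that add atoms: formaldehyde C=O
Why: Directed ortho-lithiation should occur at the ring carbon flanked by fluorine and a benzyloxy group (the most acidic position), and the aryllithium, kept cold to avoid loss of LiF, is hydroxymethylated by formaldehyde.

Step 3
Reactants: 4 [2,4-bis(benzyloxy)-6-fluorophenyl]methanol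
Product: 5 1,5-bis(benzyloxy)-3-fluoro-2-[(phenylsulfanyl)methyl]benzene
Conditions: PhSH, ZnI2 (0.5 equiv), ClCH2CH2Cl, rt
Reagents that add atoms: thiophenol Sc1ccccc1
Why: ZnI2-promoted ionisation of the electron-rich benzylic alcohol gives a stabilised benzylic cation that the thiol captures (Lewis-acid-mediated thioetherification), installing the sulfur that acidifies C4 now and leaves from it later.

Step 4
Reactants: 6 4-bromo-1,2-bis(benzyloxy)benzene; 7 methyl 2,2-dimethoxyacetate
Product: 9 1-[3,4-bis(benzyloxy)phenyl]-2,2-dimethoxyethan-1-one, via aryllithium 8 (not isolated)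
Conditions: n-BuLi, THF, −78 °C; then added to 7 (1.5 equiv), THF, −78 °C
Reagents that add atoms: none
Why: Bromine–lithium exchange followed by acylation of the aryllithium by the α,α-dialkoxy ester, whose chelated tetrahedral adduct should resist a second addition at −78 °C under inverse addition.

Step 5
Reactants: 9 1-[3,4-bis(benzyloxy)phenyl]-2,2-dimethoxyethan-1-one
Product: 10 (1R)-1-[3,4-bis(benzyloxy)phenyl]-2,2-dimethoxyethan-1-ol
Conditions: RuCl[(S,S)-TsDPEN](p-cymene) (1 mol %), HCO2H–Et3N (5:2), CH2Cl2, rt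
Reagents that add atoms: none
Why: Noyori asymmetric transfer hydrogenation of an aryl ketone, in which the (S,S)-catalyst should deliver hydride with the same facial sense as for aryl methyl ketones (the descriptor is R because the acetal carbon outranks the aryl group), setting the future C2.

Step 6
Reactants: 10 (1R)-1-[3,4-bis(benzyloxy)phenyl]-2,2-dimethoxyethan-1-ol
Product: 11 (2R)-2-[3,4-bis(benzyloxy)phenyl]-2-hydroxyacetaldehyde
Conditions: 1 M aq. HCl, THF, rt
Reagents that add atoms: water O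
Why: Acid-catalysed acetal hydrolysis, mild enough that enolisation toward the enediol (the path to racemisation) should stay slow, the aldehyde being collected as its hemiacetal dimer.

Step 7
Reactants: 5 1,5-bis(benzyloxy)-3-fluoro-2-[(phenylsulfanyl)methyl]benzene; 11 (2R)-2-[3,4-bis(benzyloxy)phenyl]-2-hydroxyacetaldehyde
Product: 16 (2R,3S)-5,7-bis(benzyloxy)-2-[3,4-bis(benzyloxy)phenyl]-4-(phenylsulfanyl)chroman-3-ol (2,3-cis; C4 epimers), via lithiated sulfide 12 (not isolated), via lithium alkoxide 13 (not isolated), via dilithium diolate 14 (not isolated), via monolithium alkoxide 15 (not isolated)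
Conditions: 5, LiN(i-Pr)2, THF, −78 °C; 11, LiN(SiMe3)2, THF, −78 °C, added by cannula; then AcOH (1.0 equiv), DMPU, −78 → 65 °C
Reagents that add atoms: none
Why: The thio-stabilised benzyllithium 12 adds to the aldehyde carbon of 13 (C3–C4), and after the diolate 14 has been buffered to the mono-alkoxide 15 the benzylic oxygen O1 displaces fluoride at C8a through a Meisenheimer adduct (O1–C8a). The closest known reactions are the Cram-chelate addition of organolithiums to α-oxygenated aldehydes and the intramolecular SNAr etherification of fluoroarenes by tethered alkoxides. Ring C closes in a six-membered SNAr mode, favoured over five-membered attack by O3 because that closure is strained and because the more acidic benzylic hydroxyl is the one that stays deprotonated in 15. C2 comes unchanged from 11, C3 is set by chelation control (the nucleophile enters the five-membered lithium chelate anti to the aryl group, giving the syn diol and hence the 2,3-cis ring), and C4 forms as a mixture that does not matter because it is ionised in steps 10 and 11. The step needs addition to outrun enolisation of the aldehyde and needs the sulfur-acidified C4–H not to trigger β-elimination: the α-oxido group makes 13 resistant to deprotonation at C2, and the free C3 hydroxyl of 15 is too poor a leaving group to be expelled.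

Step 8
Reactants: 16 (2R,3S)-5,7-bis(benzyloxy)-2-[3,4-bis(benzyloxy)phenyl]-4-(phenylsulfanyl)chroman-3-ol; 17 3,4,5-tris(benzyloxy)benzoic acid
Product: 18 (2R,3S)-5,7-bis(benzyloxy)-2-[3,4-bis(benzyloxy)phenyl]-4-(phenylsulfanyl)chroman-3-yl 3,4,5-tris(benzyloxy)benzoate (C4 epimers)
Conditions: DCC, DMAP, CH2Cl2, rt
Reagents that add atoms: none
Why: Steglich esterification of the axial secondary alcohol with the protected gallic acid, which touches no stereocentre.

Step 9
Reactants: 19 (+)-catechin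
Product: 20 5,7,3',4'-tetra-O-benzyl-(+)-catechin
Conditions: BnBr, K2CO3, DMF, 0 °C → rt
Reagents that add atoms: benzyl bromide BrCc1ccccc1
Why: Williamson etherification of the four phenols, which are far more acidic than the secondary alcohol and should react selectively under carbonate base.

Step 10
Reactants: 18 gallate thioether (C4 epimers); 20 5,7,3',4'-tetra-O-benzyl-(+)-catechin
Product: 21 5,7,3',4'-tetra-O-benzyl-3-O-[3,4,5-tris(benzyloxy)benzoyl]epicatechin-(4β→8)-5,7,3',4'-tetra-O-benzylcatechin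
Conditions: AgBF4, 2,6-di-tert-butyl-4-methylpyridine, 4 Å MS, CH2Cl2, −40 → 0 °C; 20 (4 equiv)
Reagents that add atoms: none
Why: Silver-assisted heterolysis of the benzylic C4–S bond gives the C4 cation (stabilised by the ring A oxygens and bridged on the α-face by the gallate carbonyl), which alkylates C8 of 20 in a Friedel–Crafts-type flavan-4-yl coupling from the β-face, anti to the C2 aryl and C3 ester groups, so both C4 epimers of 18 should converge on the 4β→8 bond while excess 20 suppresses self-condensation.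

Step 11
Reactants: 18 gallate thioether (C4 epimers); 21 protected epicatechin gallate-(4β→8)-catechin dimer
Product: 22 octadeca-O-benzyl epicatechin-3-O-gallate-(4β→8)-epicatechin-3-O-gallate-(4β→8)-catechin
Conditions: AgBF4, 2,6-di-tert-butyl-4-methylpyridine, 4 Å MS, CH2Cl2, −40 → 0 °C; slow addition of 18 to 21 (2 equiv)
Reagents that add atoms: none
Why: The same thiophilic activation and Friedel–Crafts-type coupling, in which the cation from 18 should attack C8 of the upper unit of 21 (the most accessible phloroglucinol-type carbon) anti to its C2 aryl and C3 gallate groups, setting the second 4β→8 bond, with slow addition keeping self-coupling of 18 low.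

Step 12
Reactants: 22 octadeca-O-benzyl trimer
Product: 23 epicatechin-3-O-gallate-(4β→8)-epicatechin-3-O-gallate-(4β→8)-catechin (CNP0269915.2)
Conditions: H2 (1 atm), Pd(OH)2/C, THF–MeOH–H2O, rt
Reagents that add atoms: none
Why: Global hydrogenolysis of the eighteen benzyl ethers over Pd(OH)2/C should leave the two gallate esters, the interflavan C–C bonds and all stereocentres untouched.

Compound list
1 | 1,3,5-trifluorobenzene | Fc1cc(F)cc(F)c1 | starting material
2 | 1,3-bis(benzyloxy)-5-fluorobenzene | Fc1cc(OCc2ccccc2)cc(OCc2ccccc2)c1 | intermediate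
3 | [2,4-bis(benzyloxy)-6-fluorophenyl]lithium | [Li]c1c(F)cc(OCc2ccccc2)cc1OCc1ccccc1 | intermediate
4 | [2,4-bis(benzyloxy)-6-fluorophenyl]methanol | OCc1c(F)cc(OCc2ccccc2)cc1OCc1ccccc1 | intermediate
5 | 1,5-bis(benzyloxy)-3-fluoro-2-[(phenylsulfanyl)methyl]benzene | Fc1cc(OCc2ccccc2)cc(OCc2ccccc2)c1CSc1ccccc1 | intermediate
6 | 4-bromo-1,2-bis(benzyloxy)benzene | Brc1ccc(OCc2ccccc2)c(OCc2ccccc2)c1 | starting material
7 | methyl 2,2-dimethoxyacetate | COC(OC)C(=O)OC | starting material
8 | [3,4-bis(benzyloxy)phenyl]lithium | [Li]c1ccc(OCc2ccccc2)c(OCc2ccccc2)c1 | intermediate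
9 | 1-[3,4-bis(benzyloxy)phenyl]-2,2-dimethoxyethan-1-one | COC(OC)C(=O)c1ccc(OCc2ccccc2)c(OCc2ccccc2)c1 | intermediate
10 | (1R)-1-[3,4-bis(benzyloxy)phenyl]-2,2-dimethoxyethan-1-ol | COC(OC)[C@H](O)c1ccc(OCc2ccccc2)c(OCc2ccccc2)c1 | intermediate
11 | (2R)-2-[3,4-bis(benzyloxy)phenyl]-2-hydroxyacetaldehyde | O=C[C@H](O)c1ccc(OCc2ccccc2)c(OCc2ccccc2)c1 | intermediate
12 | benzylic lithio derivative of 5 | [Li]C(Sc1ccccc1)c1c(F)cc(OCc2ccccc2)cc1OCc1ccccc1 | intermediate
13 | lithium alkoxide of 11 | [Li+].O=C[C@H]([O-])c1ccc(OCc2ccccc2)c(OCc2ccccc2)c1 | intermediate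
14 | dilithium (1R,2S)-1-[3,4-bis(benzyloxy)phenyl]-3-[2,4-bis(benzyloxy)-6-fluorophenyl]-3-(phenylsulfanyl)propane-1,2-diolate (syn; C3 epimers) | [Li+].[Li+].[O-][C@H](C(Sc1ccccc1)c1c(F)cc(OCc2ccccc2)cc1OCc1ccccc1)[C@H]([O-])c1ccc(OCc2ccccc2)c(OCc2ccccc2)c1 | intermediate
15 | monolithium 1-alkoxide of the same syn diol | [Li+].O[C@H](C(Sc1ccccc1)c1c(F)cc(OCc2ccccc2)cc1OCc1ccccc1)[C@H]([O-])c1ccc(OCc2ccccc2)c(OCc2ccccc2)c1 | intermediate
16 | (2R,3S)-5,7-bis(benzyloxy)-2-[3,4-bis(benzyloxy)phenyl]-4-(phenylsulfanyl)chroman-3-ol (2,3-cis; C4 epimers) | O[C@@H]1C(Sc2ccccc2)c2c(OCc3ccccc3)cc(OCc3ccccc3)cc2O[C@@H]1c1ccc(OCc2ccccc2)c(OCc2ccccc2)c1 | intermediate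
17 | 3,4,5-tris(benzyloxy)benzoic acid | OC(=O)c1cc(OCc2ccccc2)c(OCc2ccccc2)c(OCc2ccccc2)c1 | starting material
18 | 3-O-[3,4,5-tris(benzyloxy)benzoyl] ester of 16 (C4 epimers) | O=C(O[C@@H]1C(Sc2ccccc2)c2c(OCc3ccccc3)cc(OCc3ccccc3)cc2O[C@@H]1c1ccc(OCc2ccccc2)c(OCc2ccccc2)c1)c1cc(OCc2ccccc2)c(OCc2ccccc2)c(OCc2ccccc2)c1 | intermediate
19 | (+)-catechin | O[C@H]1Cc2c(O)cc(O)cc2O[C@@H]1c1ccc(O)c(O)c1 | starting material
20 | 5,7,3',4'-tetra-O-benzyl-(+)-catechin | O[C@H]1Cc2c(OCc3ccccc3)cc(OCc3ccccc3)cc2O[C@@H]1c1ccc(OCc2ccccc2)c(OCc2ccccc2)c1 | intermediate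
21 | tetra-O-benzyl-3-O-[tris(benzyloxy)benzoyl]epicatechin-(4β→8)-tetra-O-benzylcatechin | O=C(O[C@@H]1[C@@H](c2c(OCc4ccccc4)cc(OCc4ccccc4)c3c2O[C@H](c2ccc(OCc4ccccc4)c(OCc4ccccc4)c2)[C@@H](O)C3)c2c(OCc3ccccc3)cc(OCc3ccccc3)cc2O[C@@H]1c1ccc(OCc2ccccc2)c(OCc2ccccc2)c1)c1cc(OCc2ccccc2)c(OCc2ccccc2)c(OCc2ccccc2)c1 | intermediate
22 | octadeca-O-benzyl epicatechin-3-O-gallate-(4β→8)-epicatechin-3-O-gallate-(4β→8)-catechin | O=C(O[C@@H]1[C@@H](c2c(OCc5ccccc5)cc(OCc5ccccc5)c3c2O[C@H](c2ccc(OCc5ccccc5)c(OCc5ccccc5)c2)[C@@H](O)C3)c2c(OCc5ccccc5)cc(OCc5ccccc5)c([C@H]3c4c(OCc5ccccc5)cc(OCc5ccccc5)cc4O[C@H](c4ccc(OCc5ccccc5)c(OCc5ccccc5)c4)[C@@H]3OC(=O)c3cc(OCc5ccccc5)c(OCc5ccccc5)c(OCc5ccccc5)c3)c2O[C@@H]1c1ccc(OCc2ccccc2)c(OCc2ccccc2)c1)c1cc(OCc2ccccc2)c(OCc2ccccc2)c(OCc2ccccc2)c1 | intermediate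
23 | epicatechin-3-O-gallate-(4β→8)-epicatechin-3-O-gallate-(4β→8)-catechin (CNP0269915.2) | O=C(O[C@@H]1[C@@H](c2c(O)cc(O)c3c2O[C@H](c2ccc(O)c(O)c2)[C@@H](O)C3)c2c(O)cc(O)c([C@H]3c4c(O)cc(O)cc4O[C@H](c4ccc(O)c(O)c4)[C@@H]3OC(=O)c3cc(O)c(O)c(O)c3)c2O[C@@H]1c1ccc(O)c(O)c1)c1cc(O)c(O)c(O)c1 | target

Total step count: 12. Longest linear sequence: 8 steps (steps 1, 2, 3, 7, 8, 10, 11, 12; the branch through steps 4, 5, 6 is equally long).

Steps most likely to fail

Step 7. The ring closure may go astray in several ways: fluoride may be displaced by the C3 oxygen (five-membered closure), chelation control may erode in the addition, the lithium alkoxide may displace fluoride too slowly, or 5 may be lithiated on the ring next to fluorine and decompose through an aryne. The fallback abandons the construction of ring C and takes the epicatechin gallate units from the chiral pool. Setting out from 20, Dess–Martin oxidation gives the flavan-3-one F1. Reduction with LiBH(s-Bu)3 at −78 °C, from the face anti to the C2 aryl group, gives 5,7,3',4'-tetra-O-benzylepicatechin F2. Steglich esterification with 17 gives the gallate F3. DDQ oxidation in the presence of 2-ethoxyethanol gives the 4β-(2-ethoxyethoxy) gallate F4. F4 takes the place of 18 in steps 10 and 11 under TMSOTf activation at −78 °C and so comes back to the route at 21.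

Step 11. The cation from 18 may be consumed by a second molecule of 18 (oligomerisation), or it may attack 21 at C6 of either unit instead of C8 of the upper unit. The fallback reverses the order of assembly and uses two orthogonal leaving groups. Setting out from 18, AgBF4 in CH2Cl2 containing methanol exchanges the thioether for the 4β-methyl ether F5. TMSOTf at −78 °C ionises F5 but not a C4–S bond, so F5 alkylates C8 of 18 (used in excess) to give the upper–middle dimer F6, which still carries the phenylthio group. AgBF4 activation of F6 in the presence of excess 20 then forms the lower interflavan bond and comes back to the route at 22.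

Step 6. The α-hydroxy aldehyde may partly racemise, or isomerise to the hydroxy ketone, during the acidic unmasking of the acetal. The fallback is a cyanohydrin route that needs no acetal hydrolysis. Setting out from 6, the aryllithium 8 is formylated with DMF to 3,4-bis(benzyloxy)benzaldehyde F7. An (R)-selective hydroxynitrile lyase adds HCN to give the (R)-cyanohydrin F8. Silylation (Me3SiCl, imidazole) gives the silyl ether F9. Reduction with i-Bu2AlH at −78 °C and a buffered aqueous work-up (pH 5) hydrolyse the imine and the silyl ether and come back to the route at 11.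

Further compounds
F1 | step 7 | (2R)-5,7-bis(benzyloxy)-2-[3,4-bis(benzyloxy)phenyl]chroman-3-one | O=C1Cc2c(OCc3ccccc3)cc(OCc3ccccc3)cc2O[C@@H]1c1ccc(OCc2ccccc2)c(OCc2ccccc2)c1
F2 | step 7 | 5,7,3',4'-tetra-O-benzyl-(−)-epicatechin | O[C@@H]1Cc2c(OCc3ccccc3)cc(OCc3ccccc3)cc2O[C@@H]1c1ccc(OCc2ccccc2)c(OCc2ccccc2)c1
F3 | step 7 | 5,7,3',4'-tetra-O-benzylepicatechin 3-O-[3,4,5-tris(benzyloxy)benzoate] | O=C(O[C@@H]1Cc2c(OCc3ccccc3)cc(OCc3ccccc3)cc2O[C@@H]1c1ccc(OCc2ccccc2)c(OCc2ccccc2)c1)c1cc(OCc2ccccc2)c(OCc2ccccc2)c(OCc2ccccc2)c1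
F4 | step 7 | 4β-(2-ethoxyethoxy)-5,7,3',4'-tetra-O-benzylepicatechin 3-O-[3,4,5-tris(benzyloxy)benzoate] | O=C(O[C@@H]1[C@@H](OCCOCC)c2c(OCc3ccccc3)cc(OCc3ccccc3)cc2O[C@@H]1c1ccc(OCc2ccccc2)c(OCc2ccccc2)c1)c1cc(OCc2ccccc2)c(OCc2ccccc2)c(OCc2ccccc2)c1
F5 | step 11 | 4β-methoxy-5,7,3',4'-tetra-O-benzylepicatechin 3-O-[3,4,5-tris(benzyloxy)benzoate] | O=C(O[C@@H]1[C@@H](OC)c2c(OCc3ccccc3)cc(OCc3ccccc3)cc2O[C@@H]1c1ccc(OCc2ccccc2)c(OCc2ccccc2)c1)c1cc(OCc2ccccc2)c(OCc2ccccc2)c(OCc2ccccc2)c1
F6 | step 11 | protected epicatechin gallate-(4β→8)-[4-(phenylsulfanyl)epicatechin gallate] dimer (C4 epimers at the thio-bearing unit) | O=C(O[C@@H]1C(Sc2ccccc2)c2c(OCc5ccccc5)cc(OCc5ccccc5)c([C@H]3c4c(OCc5ccccc5)cc(OCc5ccccc5)cc4O[C@H](c4ccc(OCc5ccccc5)c(OCc5ccccc5)c4)[C@@H]3OC(=O)c3cc(OCc5ccccc5)c(OCc5ccccc5)c(OCc5ccccc5)c3)c2O[C@@H]1c1ccc(OCc2ccccc2)c(OCc2ccccc2)c1)c1cc(OCc2ccccc2)c(OCc2ccccc2)c(OCc2ccccc2)c1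
F7 | step 6 | 3,4-bis(benzyloxy)benzaldehyde | O=Cc1ccc(OCc2ccccc2)c(OCc2ccccc2)c1
F8 | step 6 | (2R)-2-[3,4-bis(benzyloxy)phenyl]-2-hydroxyacetonitrile | N#C[C@H](O)c1ccc(OCc2ccccc2)c(OCc2ccccc2)c1
F9 | step 6 | (2R)-2-[3,4-bis(benzyloxy)phenyl]-2-[(trimethylsilyl)oxy]acetonitrile | N#C[C@H](O[Si](C)(C)C)c1ccc(OCc2ccccc2)c(OCc2ccccc2)c1
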